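(All runs stem from a simulated flask with made-up constants.)

The left-handed product came late: Saturday's run showed 0.5% at 2.00 h, then 10.0% at 6.00 h.

| flask | left-handed substrate | right-handed substrate | solid reagent | free catalyst | remark | time |
|---|---|---|---|---|---|---|
| Saturday's | 0.050 M | 0.050 M | 0.060 M | 0.20 mM | run made earlier |  |
| Thursday's | 0.20 M | 0.20 M | 0.060 M | 0.20 mM | run made earlier |  |
| Friday's | 0.10 M | 0.10 M | 0.060 M | 0.10 mM | run made earlier |  |
| flask | 0.10 M | 0.10 M | 0.0600 M | 0.20 mM |  | 10 h |

- Saturday's (time / h: left-handed product / %, left-handed substrate / %): 0.500: 2.2, 48.3; 0.833: 1.4, 51.1; 1.33: 1.8, 48.2; 2.00: 0.5, 47.7; 4.00: 4.8, 43.4; 6.00: 10.0, 42.0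
- Thursday's (time / h: left-handed product / %, left-handed substrate / %): 0.500: 0, 49.8; 0.833: 0.5, 50.3; 1.33: 0.3, 49.6; 2.00: 0, 49.2; 4.00: 3.4, 51.0; 6.00: 3.6, 47.3
- Friday's (time / h: left-handed product / %, left-handed substrate / %): 1.33: 1.3, 50.1; 2.50: 0, 49.9; 4.00: 2.5, 47.6; 5.00: 1.3, 48.8; 6.00: 1.5, 46.6

(each reading ± 1 percentage point)

- free catalyst is single-handed; left-handed substrate and right-handed substrate are mirror images of each other, charged as a racemate, each of them at the stated concentration
- solid, in amounts per volume of the solution: solid reagent
- the analysis behind the earlier runs scatters by 1 percentage point, standard deviation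
- candidate steps: free catalyst + left-handed substrate <-> catalyst intermediate A; free catalyst + right-handed substrate <-> catalyst intermediate B; partner + catalyst intermediate A -> free catalyst + left-handed product; partner + catalyst intermediate B -> free catalyst + right-handed product; solid reagent <-> partner
- at the start none of the solid reagent is in solution

- summer: doubling the dissolution coefficient of the solid reagent, all else as stated
- spring: doubling the solubility of the solid reagent, all else as stated
- midnight: doubling the amount of free catalyst, all else as stated

1. amount of left-handed product at 10 h, in percent of the left-handed substrate and right-handed substrate together charged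
2. the change that raises the amount of left-handed product at 10 h, in percent of the left-handed substrate and right-handed substrate together charged most ("none" if none brings more than 2 percentage points) (summer / spring / midnight / none)
3. amount of left-handed product at 10 h, in percent of the left-handed substrate and right-handed substrate together charged, after midnight

So I froze one rate, the turnover frequency: left-handed product made per catalyst charged per hour, once the lag is over. I read it from the last rise in each run:

Saturday's 11.9 /h; Thursday's 18.0 /h; Friday's 8.57 /h

Friday's is a rough reading, with a scatter of 1 percentage point on a rise of 1.5 points. Between Saturday's and Thursday's substrate the apparent order was 0.300, so their geometric mean, 14.6 /h, suits the flask. Friday's run has the flask's substrate, so I averaged the two: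

frequency: 11.6 /h
full pace for 10 h: 11.6%
lag of 2.00 h: × 0.800, giving 9.28%
falling left-handed substrate, reckoned on its own charge: × 0.940
my estimate: 8.72%

Midnight doubles the pace, and the same reckoning, again on the left-handed substrate's own charge, gives 16.1%. The runs give no frequency for spring or summer, so I chose midnight.

The forecast differed, with 12.5%, 20% after midnight, and spring as best: “Doubling solubility doubles partner directly”.

The flask gave 9.85%; midnight was best, reaching 16.7%.

    free catalyst + left-handed substrate ⇌ catalyst intermediate A (K = 41.0 /M, k = 38000 /M/h)
    free catalyst + right-handed substrate ⇌ catalyst intermediate B (K = 79.0 /M, k = 37000 /M/h)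
    partner + catalyst intermediate A → free catalyst + left-handed product (k = 1200 /M/h)
    partner + catalyst intermediate B → free catalyst + right-handed product (k = 37.0 /M/h)
    solid reagent ⇌ partner, rate k5*(cs5 - [partner]) while solid is left; crystals form when [partner] > cs5 (solubility = 38.0 mM, k = 0.590 /h)

In the flask the turnover frequency over the second half of the time was 11.1 /h, and at 10.0 h partner was made 1.04 times as fast as it was used, standing at 0.0339 M. In the flask left until 40 h, solid reagent reached 0% and partner 0.00694 M, and the frequency after 10 h averaged 4.89 /h, ending at 24.5% left-handed product.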